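## Structural features

The target is a germacrane-type sesquiterpene lactone. Its ten-membered carbocycle (ring A, C1–C10) is bridged from C3 to C10 by an oxygen atom, so that O, C3, C2, C1 and C10 form a 3(2H)-furanone (ring B). Ring A is also fused at C6–C7 to a trans α-methylene-γ-butyrolactone (ring C: C6, C7, C11, C12, O). Three contiguous stereocentres, C6 (R), C7 (R) and C8 (R, bearing the 3-methylbutanoate), lie on one flank of ring A; the quaternary C10 (S), with its methyl group and the bridging oxygen, is separated from them by the C9 methylene. The C4=C5 alkene is trisubstituted and Z (C3 cis to C6), carries the C15 hydroxymethyl group and forms a cross-conjugated dienone with ring B. Fragile elements are the exocyclic methylene lactone (a Michael acceptor), the vinylogous ester, the allylic C15 alcohol and the C8 ester flanked by oxygenated carbons. In any C8 ketone precursor the C7 hydrogen is also fragile, being α to the carbonyl, allylic to C11=C13 and β to the C6 oxygen. The real difficulty is to close the strained, oxygen-bridged ten-membered ring around a Z alkene while creating the quaternary C10 in the correct sense relative to the distant C6–C8 triad. The feature exploited is that the C1 carbonyl and the C8 oxygen are 1,4-related through C10–C9. C10 is C2 of furanone ring B, whose enolate is an aromatic 3-oxidofuran, and C9 is α to C8, so the C9–C10 bond of ring A can be formed by alkylating that furanolate with an α-bromo ketone.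

## Logic of the disconnections

30 ⇒ 29. The O–Si bond at C15 is cut last. A free primary allylic C15 hydroxyl would compete in the oxidative lactonisation, so it stays silylated until the end. The forward step must remove silicon without touching the methylene lactone, the ester or the vinylogous ester.

29 ⇒ 26. The lactone is opened at C12–O and C12 is taken down to the alcohol level, giving a 6,12-diol. This keeps the Michael acceptor out of every basic step. The forward oxidant must prefer the primary C12 hydroxyl over the secondary, also allylic, C6 hydroxyl. C8 must already be acylated so that only the 6,12-lactone can form.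

26 ⇒ 25 ⇒ 24. The two O–Si bonds at C6 and C12 and the acyl–O bond at C8 are cut. C6 and C12 carry the same triethylsilyl group, a change from a benzyl-type ether at C12. This lets one mild operation unveil both and avoids an oxidative debenzylation next to the dienone. The demand is a clear lability gap to the C15 silyl ether.

24 ⇒ 23. The C8–H bond is cut, returning the C8 ketone left by the ring closure. The forward reduction must deliver hydride to one face of a hindered ring ketone to give 8R.

23 ⇒ 21. The C9–C10 bond is cut. This opens ring A, removes the quaternary centre and leaves an acyclic chain carrying a 2-methyl-3(2H)-furanone and a bromomethyl ketone. The forward step must favour C- over O-alkylation, C10 over C7 deprotonation, ring closure over oligomerisation, and one face of the furanolate.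

21 ⇒ 18. The C8–C9 bond is cut to an N-methoxy-N-methyl amide and a bromomethyl carbenoid. An α-bromo ketone cannot survive palladium, amine or gold, so it is introduced last. The forward addition must proceed with the furanone masked.

18 ⇒ 17 ⇒ 15 + 16 + CO. The O–C3 bond of ring B is cut to a γ-hydroxy ynone, then C3–C4 and C2–C3 are cut to a Z vinyl iodide, carbon monoxide and a four-carbon alkynol. C1, C2, C10 and C14 thus come from one commercial piece and C3 from CO. The demand is carbonylation faster than direct coupling, with retention of alkene geometry.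

15 ⇒ 14 ⇒ 13 ⇒ 12. The C12–O bond and the silyl ethers are cut. The aldol delivers C12 as a methyl group, so an allylic oxidation is unavoidable; it is placed where the only electron-rich alkene is C11=C13.

12 ⇒ 11 ⇒ 9 + 5. The amide is traced to the imide, and C6–C7 is cut by an auxiliary-controlled syn-aldol, which sets C6 and C7 together. The demand is α-selective reaction of a dienolate.

5 ⇒ 4 ⇒ 2 ⇒ 1 and 9 ⇒ 6 + 7. The C4–I and C5–H bonds are cut to a mono-protected butynediol. This hydroalumination–iodination is placed before the aldol because the aluminium hydride would attack the acyl group of 11. The imide N–acyl bond is cut to auxiliary and acid chloride.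

## Other disconnections considered

Alternative 1: The cut is the O–C10 bond of ring B, leading back to a monocyclic ten-membered 3-oxo-4Z-enolide epoxidised at C1–C10 (A1). In the forward key step an acid would activate the epoxide and the C3 carbonyl oxygen would open it at the tertiary C10 with inversion. Loss of a C2 proton would then give the bridged dihydrofuranol A2, and oxidation of the C1 carbinol plus desilylation would finish the synthesis.
- In favour: the C10 configuration follows stereospecifically from the epoxide, which is better defined than the tether-controlled facial selectivity of the chosen plan. The end-game after the key step is also shorter. On both points this alternative is the better one.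
- Against: A1 already contains ring A with an E C1=C10 and a Z C4=C5 alkene, the methylene lactone and the ester, so the hardest problem, closing the ten-membered ring, is left unsolved. The acid step runs in the presence of a Michael acceptor and gives an acid-labile allylic enol ether.
- Comparison: the chosen plan makes ring A, the bridge and C10 in one bond-forming event from an acyclic chain. The alternative makes only the bridge. Overall step economy is therefore expected to favour the chosen plan unless a short route to A1 exists.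

Alternative 2: The cut is C6–C7, reached by ring contraction of a thirteen-membered allyl propargyl ether A3. In the forward key step n-BuLi would deprotonate the propargylic C6 methylene and a [2,3]-Wittig shift would form C6–C7 and break O–C13, leaving the cyclodecynol A4.
- In favour: the ring is first closed as an unstrained ether and then contracted in a concerted step, and C6 and C7 arise together. The C11 arm emerges with its C12 oxygen, so no allylic oxidation is needed; on that point this alternative is better. The relative configuration at C6/C7 should be as predictable as in the aldol of the chosen plan, an equal point.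
- Against: A4 lacks C15 and carries C3 as a ketal and C1/C10 as protected carbinols. The Z trisubstituted alkene with its hydroxymethyl group would still have to be built on a strained cycloalkyne, and ring B assembled by oxidation and cyclodehydration. C10 must be set early and independently. Strong base with several silyl ethers invites silyl migration and [1,2]-shift.
- Comparison: both plans close ring A by an anionic C–C bond formation. The chosen one also finishes ring B and C10 in the same step, needs fewer protecting groups and is expected to be markedly shorter.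

Alternative 3: The cuts are C1–C6 and O–C6, leading back to a carvone-derived bicyclic tertiary alcohol with an acrylic acid arm (A5). In the forward key step the hypoiodite (PhI(OAc)2, I2, light) would give an alkoxy radical that cleaves C1–C6. The allylic C6 centre would be captured by the carboxylate to give the ten-membered enone lactone A6.
- In favour: six-membered-ring chemistry from the chiral pool is reliable, C7 comes with the starting material, and the Z C4=C5 geometry is inherited from the ring. Ring A and ring C appear in one step. On the origin of C7 and on the alkene geometry this alternative equals or betters the chosen plan.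
- Against: the allylic intermediate can be captured at C4 or C6 and from either face. The acrylic acid is itself a radical acceptor. A6 has C10 as the α-carbon of an enone, so the O–C10 bond of ring B cannot be made by conjugate addition and needs further oxidation-level and polarity adjustments; the quaternary C10 would be set only then. A5 itself needs a long sequence.
- Comparison: the alternative gives ring A and ring C but not ring B or C10. The chosen plan gives ring A, ring B and C10 at once and leaves ring C to a standard oxidative lactonisation, so it should be shorter overall.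

Key step: step 13

Assumption: atom labels C1–C15 follow the germacrane numbering of 30 in all compounds. Racemic 16 is used because C10 is planarised in the furanolate, so 17–21 are mixtures of C10 epimers. TBS = tert-butyldimethylsilyl, TES = triethylsilyl.

Remark: the configurations of 21 and 23 (C6, C7, C10, Z C4=C5) were checked centre by centre against 30 and are consistent with it.

## Route

Step 1
Reactants: 1 but-2-yne-1,4-diol
Product: 2 4-(TBSO)but-2-yn-1-ol
Conditions: t-BuMe2SiCl (1 equiv), imidazole, 1 (3 equiv), DMF, 0 °C to rt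
Reagents that add atoms: tert-butyldimethylsilyl chloride CC(C)(C)[Si](C)(C)Cl
Why: O-Silylation of an alcohol; with the symmetrical diol in excess the mono-ether should predominate and unreacted diol is removed by aqueous extraction.

Step 2
Reactants: 2 4-(TBSO)but-2-yn-1-ol
Product: 4 (Z)-4-(TBSO)-3-iodobut-2-en-1-ol, via sodium alkenylalanate 3 (not isolated)
Conditions: NaAlH2(OCH2CH2OMe)2, THF, 0 °C to rt; then I2, −78 to 0 °C
Reagents that add atoms: iodine II
Why: Hydroxyl-directed trans-hydroalumination of a propargylic alcohol followed by iodinolysis. The alkoxide delivers hydride to C5 and aluminium to C4 within the five-membered alanate 3, and iodine replaces aluminium with retention, so the Z geometry (C6 cis to iodine) needed for C4=C5 is fixed; the silylated oxygen does not direct.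

Step 3
Reactants: 4 (Z)-4-(TBSO)-3-iodobut-2-en-1-ol
Product: 5 (Z)-4-(TBSO)-3-iodobut-2-enal
Conditions: MnO2, CH2Cl2, rt, dark
Reagents that add atoms: none
Why: Allylic alcohol oxidation under neutral conditions, which should preserve the Z β-iodo enal and the silyl ether; 5 is used directly.

Step 4
Reactants: 6 (S)-4-benzyloxazolidin-2-one; 7 3-methylbut-2-enoyl chloride
Product: 9 (S)-4-benzyl-3-(3-methylbut-2-enoyl)oxazolidin-2-one, via lithium oxazolidinide 8 (not isolated)
Conditions: n-BuLi, THF, −78 °C; then 7, −78 to 0 °C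
Reagents that add atoms: none
Why: N-Acylation of the lithiated oxazolidinone with the acid chloride (imide formation).

Step 5
Reactants: 9 (S)-4-benzyl-3-(3-methylbut-2-enoyl)oxazolidin-2-one; 5 (Z)-4-(TBSO)-3-iodobut-2-enal
Product: 11 (S)-4-benzyl-3-[(2S,3S,4Z)-6-(TBSO)-3-hydroxy-5-iodo-2-(prop-1-en-2-yl)hex-4-enoyl]oxazolidin-2-one, via boron dienolate 10 (not isolated)
Conditions: Bu2BOTf, Et3N, CH2Cl2, −78 to 0 °C; then 5, −78 to 0 °C; pH 7 buffer, MeOH, H2O2, 0 °C
Reagents that add atoms: none
Why: Evans syn-aldol reaction. γ-Deprotonation gives the Z boron dienolate 10, which reacts at its α-carbon through a chair-like six-membered transition state on the face away from the benzyl group. This sets C7 (S here) and C6 (S here) with C6–O and C7–C11 syn, the arrangement required in 30.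

Step 6
Reactants: 11 (S)-4-benzyl-3-[(2S,3S,4Z)-6-(TBSO)-3-hydroxy-5-iodo-2-(prop-1-en-2-yl)hex-4-enoyl]oxazolidin-2-one
Product: 12 (2S,3S,4Z)-6-(TBSO)-3-hydroxy-5-iodo-N-methoxy-N-methyl-2-(prop-1-en-2-yl)hex-4-enamide
Conditions: MeNH(OMe)·HCl, AlMe3, THF, −20 to 0 °C
Reagents that add atoms: N,O-dimethylhydroxylamine hydrochloride CNOC.Cl
Why: Transamination of a β-hydroxy imide with the aluminium amide made from AlMe3 and the amine salt (Weinreb amide formation); the free C6 hydroxyl directs attack to the exocyclic carbonyl and the auxiliary is released.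

Step 7
Reactants: 12 (2S,3S,4Z)-6-(TBSO)-3-hydroxy-5-iodo-N-methoxy-N-methyl-2-(prop-1-en-2-yl)hex-4-enamide
Product: 13 (2S,3S,4Z)-6-(TBSO)-5-iodo-N-methoxy-N-methyl-2-(prop-1-en-2-yl)-3-(TESO)hex-4-enamide
Conditions: Et3SiOTf, 2,6-lutidine, CH2Cl2, −78 °C
Reagents that add atoms: triethylsilyl trifluoromethanesulfonate CC[Si](CC)(CC)OS(=O)(=O)C(F)(F)F
Why: Silyl ether formation with a silyl triflate and a hindered base at low temperature, conditions that should not enolise the amide α-centre.

Step 8
Reactants: 13 (2S,3S,4Z)-6-(TBSO)-5-iodo-N-methoxy-N-methyl-2-(prop-1-en-2-yl)-3-(TESO)hex-4-enamide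
Product: 14 (2S,3S,4Z)-6-(TBSO)-2-(3-hydroxyprop-1-en-2-yl)-5-iodo-N-methoxy-N-methyl-3-(TESO)hex-4-enamide
Conditions: SeO2 (0.5 equiv), t-BuOOH, CH2Cl2, 0 °C to rt
Reagents that add atoms: tert-butyl hydroperoxide CC(C)(C)OO (source of the C12 oxygen, relayed by selenium dioxide O=[Se]=O)
Why: Allylic oxidation by SeO2 (ene reaction, then [2,3]-sigmatropic shift) with t-BuOOH as terminal oxidant. C11=C13 is the only electron-rich alkene, and hydrogen should be taken from the methyl group in preference to the electron-poor C7 methine, placing the hydroxyl on C12.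

Step 9
Reactants: 14 (2S,3S,4Z)-6-(TBSO)-2-(3-hydroxyprop-1-en-2-yl)-5-iodo-N-methoxy-N-methyl-3-(TESO)hex-4-enamide
Product: 15 (2S,3S,4Z)-6-(TBSO)-5-iodo-N-methoxy-N-methyl-3-(TESO)-2-[3-(TESO)prop-1-en-2-yl]hex-4-enamide
Conditions: Et3SiCl, imidazole, CH2Cl2, 0 °C
Reagents that add atoms: chlorotriethylsilane CC[Si](CC)(CC)Cl
Why: Silylation of the primary allylic alcohol; any C6 silyl ether lost in step 8 would be restored in the same operation.

Step 10
Reactants: 15 (2S,3S,4Z)-6-(TBSO)-5-iodo-N-methoxy-N-methyl-3-(TESO)-2-[3-(TESO)prop-1-en-2-yl]hex-4-enamide; 16 but-3-yn-2-ol (racemic)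
Product: 17 (2S,3R,4Z)-5-[(TBSO)methyl]-9-hydroxy-N-methoxy-N-methyl-6-oxo-3-(TESO)-2-[3-(TESO)prop-1-en-2-yl]dec-4-en-7-ynamide (C10 epimers)
Conditions: PdCl2(PPh3)2 (5 mol %), CuI (5 mol %), Et3N, CO (1 atm), THF, rt
Reagents that add atoms: carbon monoxide [C-]#[O+]
Why: Carbonylative Sonogashira coupling. Oxidative addition of the vinyl iodide to zerovalent palladium, CO insertion and coupling with the copper acetylide of 16 should give the cross-conjugated ynone with retention of alkene geometry; the free propargylic hydroxyl is tolerated.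

Step 11
Reactants: 17 (2S,3R,4Z)-5-[(TBSO)methyl]-9-hydroxy-N-methoxy-N-methyl-6-oxo-3-(TESO)-2-[3-(TESO)prop-1-en-2-yl]dec-4-en-7-ynamide (C10 epimers)
Product: 18 (2S,3R,4Z)-6-(TBSO)-N-methoxy-N-methyl-5-(5-methyl-4-oxo-4,5-dihydrofuran-2-yl)-3-(TESO)-2-[3-(TESO)prop-1-en-2-yl]hex-4-enamide (C10 epimers)
Conditions: (4-CF3C6H4)3PAuCl (5 mol %), AgOTf (5 mol %), toluene, rt
Reagents that add atoms: none
Why: Gold-catalysed cycloisomerisation of a γ-hydroxy alkynone to a 3(2H)-furanone under neutral conditions (π-activation of the triple bond, net transfer of the carbonyl oxygen to C1 and closure of the C10 oxygen onto C3); C10 becomes the epimerisable C2 of the furanone.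

Step 12
Reactants: 18 (2S,3R,4Z)-6-(TBSO)-N-methoxy-N-methyl-5-(5-methyl-4-oxo-4,5-dihydrofuran-2-yl)-3-(TESO)-2-[3-(TESO)prop-1-en-2-yl]hex-4-enamide (C10 epimers)
Product: 21 (3S,4R,5Z)-1-bromo-7-(TBSO)-6-(5-methyl-4-oxo-4,5-dihydrofuran-2-yl)-4-(TESO)-3-[3-(TESO)prop-1-en-2-yl]hept-5-en-2-one (C10 epimers), via lithium furanolate 19 (not isolated), via tetrahedral adduct 20 (not isolated)
Conditions: LiN(SiMe3)2 (1.05 equiv), THF, −78 °C; CH2Br2, then MeLi·LiBr, −78 °C; AcOH, −78 °C
Reagents that add atoms: dibromomethane BrCBr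
Why: Addition of the bromomethyllithium carbenoid to a Weinreb amide, which stops at the chelated tetrahedral adduct 20 and releases the α-bromo ketone only on cold acidic quench. Prior conversion of the furanone into its lithium furanolate 19 masks both its acidic C10–H and its carbonyl group during the addition.

Step 13
Reactants: 21 (3S,4R,5Z)-1-bromo-7-(TBSO)-6-(5-methyl-4-oxo-4,5-dihydrofuran-2-yl)-4-(TESO)-3-[3-(TESO)prop-1-en-2-yl]hept-5-en-2-one (C10 epimers)
Product: 23 (6R,7S,10S)-15-(TBSO)-3,10-epoxy-6,12-bis(TESO)germacra-2,4Z,11(13)-triene-1,8-dione, via caesium furanolate 22 (not isolated)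
Conditions: Cs2CO3, MeCN (degassed, 0.002 M, slow addition of 21), rt
Reagents that add atoms: none
Why: Cs2CO3 removes the C10–H of the furanone, the most acidic C–H in 21 because the conjugate base 22 is an aromatic 3-oxidofuran, and C10 of 22 then displaces bromide from C9 in an intramolecular SN2 reaction. The closest known reaction type is C2-alkylation of 2-substituted 3(2H)-furanone enolates with reactive halides, combined with macrocyclising alkylation of stabilised enolates at high dilution. Ring A closes in the 10-exo-tet mode, and because C3 and C10 are already linked through the ring oxygen the same bond completes the 11-oxabicyclo[6.2.1]undecane frame. The new quaternary centre C10 is controlled by the C6 stereocentre through allylic 1,3-strain: with the Z alkene the C6–H bond eclipses C4=C5 to avoid the furanyl group, which places C7 and the C8–C9 electrophile on one face of the planar furanolate and the silyloxy group on the other, and attack from that face gives 10S. C- over O-alkylation is favoured by the soft α-keto bromide and by geometry, since O-alkylation would have to span the planar furan as a strained meta-bridged furanophane whereas C-alkylation pyramidalises C10. Selectivity over enolisation at C7 (which would lead to loss of the C6 silyloxy group or of the C7 configuration) rests on the acidity gap and the mild heterogeneous carbonate; oligomerisation is suppressed by slow addition at high dilution, and oxygen is excluded because furanolates autoxidise at C2.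

Step 14
Reactants: 23 (6R,7S,10S)-15-(TBSO)-3,10-epoxy-6,12-bis(TESO)germacra-2,4Z,11(13)-triene-1,8-dione
Product: 24 (6R,7R,8R,10S)-15-(TBSO)-3,10-epoxy-8-hydroxy-6,12-bis(TESO)germacra-2,4Z,11(13)-trien-1-one
Conditions: (S)-2-methyl-CBS-oxazaborolidine, catecholborane, toluene, −78 to −40 °C
Reagents that add atoms: none
Why: Corey–Bakshi–Shibata reduction with catecholborane, which at low temperature should neither hydroborate the alkenes nor reduce the vinylogous ester carbonyl. With the branched C7 as the large and the C9 methylene as the small substituent, the (S)-catalyst should deliver hydride to the face that gives the 8R alcohol (C8–O cis to C7–C11 on the ring).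

Step 15
Reactants: 24 (6R,7R,8R,10S)-15-(TBSO)-3,10-epoxy-8-hydroxy-6,12-bis(TESO)germacra-2,4Z,11(13)-trien-1-one
Product: 25 (6R,7R,8R,10S)-15-(TBSO)-3,10-epoxy-8-(3-methylbutanoyloxy)-6,12-bis(TESO)germacra-2,4Z,11(13)-trien-1-one
Conditions: (Me2CHCH2CO)2O, DMAP, Et3N, CH2Cl2, 0 °C to rt
Reagents that add atoms: 3-methylbutanoic anhydride CC(C)CC(=O)OC(=O)CC(C)C
Why: DMAP-catalysed esterification of the secondary alcohol with the anhydride; the ester also prevents the C8 oxygen from competing in the later lactonisation.

Step 16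
Reactants: 25 (6R,7R,8R,10S)-15-(TBSO)-3,10-epoxy-8-(3-methylbutanoyloxy)-6,12-bis(TESO)germacra-2,4Z,11(13)-trien-1-one
Product: 26 (6R,7S,8R,10S)-15-(TBSO)-3,10-epoxy-6,12-dihydroxy-8-(3-methylbutanoyloxy)germacra-2,4Z,11(13)-trien-1-one
Conditions: PPTS, MeOH/CH2Cl2, 0 °C
Reagents that add atoms: none
Why: Acid-catalysed methanolysis of silyl ethers; both triethylsilyl ethers are far more labile than the primary tert-butyldimethylsilyl ether at C15, so the 6,12-diol should be released in one operation.

Step 17
Reactants: 26 (6R,7S,8R,10S)-15-(TBSO)-3,10-epoxy-6,12-dihydroxy-8-(3-methylbutanoyloxy)germacra-2,4Z,11(13)-trien-1-one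
Product: 29 (6R,7R,8R,10S)-15-(TBSO)-3,10-epoxy-8-(3-methylbutanoyloxy)-1-oxogermacra-2,4Z,11(13)-trien-12,6-olide, via hydroxy enal 27 (not isolated), via lactol 28 (not isolated)
Conditions: TEMPO (0.2 equiv), PhI(OAc)2 (2.5 equiv), CH2Cl2, rt
Reagents that add atoms: none
Why: Oxoammonium (TEMPO) oxidation with PhI(OAc)2 as terminal oxidant, selective for the primary C12 alcohol over the secondary C6 alcohol. Enal 27 closes with the C6 hydroxyl to lactol 28, which is oxidised further to the α-methylene-γ-lactone (oxidative lactonisation of a 1,4-diol); the trans ring fusion follows from C6 and C7.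

Step 18
Reactants: 29 (6R,7R,8R,10S)-15-(TBSO)-3,10-epoxy-8-(3-methylbutanoyloxy)-1-oxogermacra-2,4Z,11(13)-trien-12,6-olide
Product: 30 (6R,7R,8R,10S)-3,10-epoxy-15-hydroxy-8-(3-methylbutanoyloxy)-1-oxogermacra-2,4Z,11(13)-trien-12,6-olide (CNP0171896.1)
Conditions: HF·pyridine, pyridine, THF, 0 °C
Reagents that add atoms: none
Why: Fluoride-mediated silyl ether cleavage under buffered, weakly acidic conditions that should spare the methylene lactone, the ester and the vinylogous ester.

## Compound list

1 | but-2-yne-1,4-diol | OCC#CCO | starting material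
2 | 4-(TBSO)but-2-yn-1-ol | OCC#CCO[Si](C)(C)C(C)(C)C | intermediate
3 | sodium 3-[(TBSO)methyl]-2,2-bis(2-methoxyethoxy)-2,5-dihydro-1,2-oxaaluminol-2-uide (cyclic alkenylalanate, not isolated) | COCCO[Al-]1(OCCOC)OCC=C1CO[Si](C)(C)C(C)(C)C.[Na+] | intermediate
4 | (Z)-4-(TBSO)-3-iodobut-2-en-1-ol | OC/C=C(\I)CO[Si](C)(C)C(C)(C)C | intermediate
5 | (Z)-4-(TBSO)-3-iodobut-2-enal | O=C/C=C(\I)CO[Si](C)(C)C(C)(C)C | intermediate
6 | (S)-4-benzyloxazolidin-2-one | O=C1N[C@@H](Cc2ccccc2)CO1 | starting material
7 | 3-methylbut-2-enoyl chloride | CC(C)=CC(=O)Cl | starting material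
8 | lithium (S)-4-benzyl-2-oxooxazolidin-3-ide (not isolated) | O=C1[N-][C@@H](Cc2ccccc2)CO1.[Li+] | intermediate
9 | (S)-4-benzyl-3-(3-methylbut-2-enoyl)oxazolidin-2-one | CC(C)=CC(=O)N1C(=O)OC[C@@H]1Cc1ccccc1 | intermediate
10 | (S)-4-benzyl-3-[(1Z)-1-(dibutylboranyloxy)-3-methylbuta-1,3-dienyl]oxazolidin-2-one (boron dienolate, not isolated) | C=C(C)/C=C(\OB(CCCC)CCCC)N1C(=O)OC[C@@H]1Cc1ccccc1 | intermediate
11 | (S)-4-benzyl-3-[(2S,3S,4Z)-6-(TBSO)-3-hydroxy-5-iodo-2-(prop-1-en-2-yl)hex-4-enoyl]oxazolidin-2-one | O=C1OC[C@H](Cc2ccccc2)N1C(=O)[C@@H](C(C)=C)[C@H](O)/C=C(\I)CO[Si](C)(C)C(C)(C)C | intermediate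
12 | (2S,3S,4Z)-6-(TBSO)-3-hydroxy-5-iodo-N-methoxy-N-methyl-2-(prop-1-en-2-yl)hex-4-enamide | CON(C)C(=O)[C@@H](C(C)=C)[C@H](O)/C=C(\I)CO[Si](C)(C)C(C)(C)C | intermediate
13 | (2S,3S,4Z)-6-(TBSO)-5-iodo-N-methoxy-N-methyl-2-(prop-1-en-2-yl)-3-(TESO)hex-4-enamide | CON(C)C(=O)[C@@H](C(C)=C)[C@H](O[Si](CC)(CC)CC)/C=C(\I)CO[Si](C)(C)C(C)(C)C | intermediate
14 | (2S,3S,4Z)-6-(TBSO)-2-(3-hydroxyprop-1-en-2-yl)-5-iodo-N-methoxy-N-methyl-3-(TESO)hex-4-enamide | CON(C)C(=O)[C@@H](C(=C)CO)[C@H](O[Si](CC)(CC)CC)/C=C(\I)CO[Si](C)(C)C(C)(C)C | intermediate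
15 | (2S,3S,4Z)-6-(TBSO)-5-iodo-N-methoxy-N-methyl-3-(TESO)-2-[3-(TESO)prop-1-en-2-yl]hex-4-enamide | CON(C)C(=O)[C@@H](C(=C)CO[Si](CC)(CC)CC)[C@H](O[Si](CC)(CC)CC)/C=C(\I)CO[Si](C)(C)C(C)(C)C | intermediate
16 | but-3-yn-2-ol (racemic) | CC(O)C#C | starting material
17 | (2S,3R,4Z)-5-[(TBSO)methyl]-9-hydroxy-N-methoxy-N-methyl-6-oxo-3-(TESO)-2-[3-(TESO)prop-1-en-2-yl]dec-4-en-7-ynamide (C10 epimers) | CON(C)C(=O)[C@@H](C(=C)CO[Si](CC)(CC)CC)[C@H](O[Si](CC)(CC)CC)/C=C(/CO[Si](C)(C)C(C)(C)C)C(=O)C#CC(C)O | intermediate
18 | (2S,3R,4Z)-6-(TBSO)-N-methoxy-N-methyl-5-(5-methyl-4-oxo-4,5-dihydrofuran-2-yl)-3-(TESO)-2-[3-(TESO)prop-1-en-2-yl]hex-4-enamide (C10 epimers) | CON(C)C(=O)[C@@H](C(=C)CO[Si](CC)(CC)CC)[C@H](O[Si](CC)(CC)CC)/C=C(/CO[Si](C)(C)C(C)(C)C)C1=CC(=O)C(C)O1 | intermediate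
19 | lithium 2-methylfuran-3-olate form of 18 (not isolated) | CON(C)C(=O)[C@@H](C(=C)CO[Si](CC)(CC)CC)[C@H](O[Si](CC)(CC)CC)/C=C(/CO[Si](C)(C)C(C)(C)C)c1cc([O-])c(C)o1.[Li+] | intermediate
20 | dilithium tetrahedral adduct of 19 with bromomethyllithium at C8 (not isolated) | CON(C)C([O-])(CBr)[C@@H](C(=C)CO[Si](CC)(CC)CC)[C@H](O[Si](CC)(CC)CC)/C=C(/CO[Si](C)(C)C(C)(C)C)c1cc([O-])c(C)o1.[Li+].[Li+] | intermediate
21 | (3S,4R,5Z)-1-bromo-7-(TBSO)-6-(5-methyl-4-oxo-4,5-dihydrofuran-2-yl)-4-(TESO)-3-[3-(TESO)prop-1-en-2-yl]hept-5-en-2-one (C10 epimers; key-step precursor) | BrCC(=O)[C@@H](C(=C)CO[Si](CC)(CC)CC)[C@H](O[Si](CC)(CC)CC)/C=C(/CO[Si](C)(C)C(C)(C)C)C1=CC(=O)C(C)O1 | intermediate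
22 | caesium 2-methylfuran-3-olate form of 21 (not isolated) | BrCC(=O)[C@@H](C(=C)CO[Si](CC)(CC)CC)[C@H](O[Si](CC)(CC)CC)/C=C(/CO[Si](C)(C)C(C)(C)C)c1cc([O-])c(C)o1.[Cs+] | intermediate
23 | (6R,7S,10S)-15-(TBSO)-3,10-epoxy-6,12-bis(TESO)germacra-2,4Z,11(13)-triene-1,8-dione (key-step product) | C=C(CO[Si](CC)(CC)CC)[C@@H]1C(=O)C[C@]2(C)OC(=CC2=O)/C(CO[Si](C)(C)C(C)(C)C)=C\[C@H]1O[Si](CC)(CC)CC | intermediate
24 | (6R,7R,8R,10S)-15-(TBSO)-3,10-epoxy-8-hydroxy-6,12-bis(TESO)germacra-2,4Z,11(13)-trien-1-one | C=C(CO[Si](CC)(CC)CC)[C@@H]1[C@H](O)C[C@]2(C)OC(=CC2=O)/C(CO[Si](C)(C)C(C)(C)C)=C\[C@H]1O[Si](CC)(CC)CC | intermediate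
25 | (6R,7R,8R,10S)-15-(TBSO)-3,10-epoxy-8-(3-methylbutanoyloxy)-6,12-bis(TESO)germacra-2,4Z,11(13)-trien-1-one | C=C(CO[Si](CC)(CC)CC)[C@@H]1[C@H](OC(=O)CC(C)C)C[C@]2(C)OC(=CC2=O)/C(CO[Si](C)(C)C(C)(C)C)=C\[C@H]1O[Si](CC)(CC)CC | intermediate
26 | (6R,7S,8R,10S)-15-(TBSO)-3,10-epoxy-6,12-dihydroxy-8-(3-methylbutanoyloxy)germacra-2,4Z,11(13)-trien-1-one | C=C(CO)[C@@H]1[C@H](OC(=O)CC(C)C)C[C@]2(C)OC(=CC2=O)/C(CO[Si](C)(C)C(C)(C)C)=C\[C@H]1O | intermediate
27 | (6R,7S,8R,10S)-15-(TBSO)-3,10-epoxy-6-hydroxy-8-(3-methylbutanoyloxy)-1-oxogermacra-2,4Z,11(13)-trien-12-al (not isolated) | C=C(C=O)[C@@H]1[C@H](OC(=O)CC(C)C)C[C@]2(C)OC(=CC2=O)/C(CO[Si](C)(C)C(C)(C)C)=C\[C@H]1O | intermediate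
28 | 12-hydroxy-6,12-epoxy lactol of 27, (6R,7R,8R,10S), C12 anomers (not isolated) | C=C1C(O)O[C@@H]2/C=C(/CO[Si](C)(C)C(C)(C)C)C3=CC(=O)[C@](C)(C[C@@H](OC(=O)CC(C)C)[C@@H]12)O3 | intermediate
29 | (6R,7R,8R,10S)-15-(TBSO)-3,10-epoxy-8-(3-methylbutanoyloxy)-1-oxogermacra-2,4Z,11(13)-trien-12,6-olide | C=C1C(=O)O[C@@H]2/C=C(/CO[Si](C)(C)C(C)(C)C)C3=CC(=O)[C@](C)(C[C@@H](OC(=O)CC(C)C)[C@@H]12)O3 | intermediate
30 | (6R,7R,8R,10S)-3,10-epoxy-15-hydroxy-8-(3-methylbutanoyloxy)-1-oxogermacra-2,4Z,11(13)-trien-12,6-olide (CNP0171896.1) | C=C1C(=O)O[C@@H]2/C=C(/CO)C3=CC(=O)[C@](C)(C[C@@H](OC(=O)CC(C)C)[C@@H]12)O3 | target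

## Step count and least certain steps

Total: 18 steps. Longest linear sequence: 17 steps (steps 1–3 and 5–18, from 1); the imide branch (step 4) joins at step 5.

**Step 13 (key step).** The most likely failure is deprotonation at C7 instead of, or after, C10. This would lead to β-elimination of the C6 silyloxy group, loss of the C7 configuration or cyclopropanone-type (Favorskii) pathways. Oligomerisation is also possible if transannular strain slows the ring closure, and poor facial selectivity at C10 is the second concern. The fallback changes the electrophile from the α-bromo ketone to a terminal epoxide, which removes the acidic ketone. Setting out from 21, Corey–Bakshi–Shibata reduction ((S)-catalyst, catecholborane) would give bromohydrin F1 with the C8 oxygen already in the configuration of 30. Cs2CO3 would close it to terminal epoxide F2. Opening of F2 at C9 by the furanolate (Cs2CO3, LiClO4, DMF, 40–60 °C, high dilution; epoxide alkylation of a stabilised enolate) would form C9–C10 and rejoin the route at 24, making step 14 unnecessary.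

**Step 12.** The most likely failure is incomplete masking of the furanone: proton transfer from C10–H to the carbenoid or to adduct 20, or attack at the furanone carbonyl. Premature ring closure or aldol reactions could also occur if 20 collapses before the furanolate is reprotonated. The fallback uses covalent instead of ionic masking. Setting out from 18, t-BuMe2SiOTf and Et3N would give the aromatic 3-silyloxyfuran F3. The same carbenoid addition would convert F3 into bromo ketone F4. CsF in MeCN at high dilution would then desilylate F4 to the furanolate of step 13 (fluoride-induced alkylation of a silyl enol ether) and rejoin the route at 23.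

**Step 14.** The most likely failure is poor or reversed facial selectivity, because the conformation of the bridged ten-membered ring may override the catalyst. The fallback uses substrate control followed by inversion. Setting out from 23, an achiral hydride (NaBH4 with CeCl3, or LiBH(s-Bu)3) would be chosen for whichever gives mainly the 8-epi alcohol F5. Mitsunobu esterification of F5 with 3-methylbutanoic acid (PPh3, diisopropyl azodicarboxylate) would give the ester with inversion and rejoin the route at 25, replacing steps 14 and 15.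

**Step 8.** The most likely failure is low regioselectivity (hydrogen abstraction at C7) and over-oxidation of the C12 alcohol to the enal, with partial loss of the C6 silyl ether under the acidic conditions. The fallback is ene-type allylic chlorination followed by substitution. Setting out from 13, HOCl (from Ca(OCl)2 and solid CO2, CH2Cl2/H2O, 0 °C) would give allylic chloride F6. CsOAc in DMF would give acetate F7, and K2CO3 in MeOH would release the alcohol, rejoining the route at 14.

**Step 10.** The most likely failure is direct, non-carbonylative coupling or slow CO insertion at the hindered alkenylpalladium intermediate flanked by two oxygenated carbons. The fallback is a two-stage acylation by Nozaki–Hiyama–Kishi addition and oxidation. Setting out from 16, NaH and 4-methoxybenzyl chloride would give ether F8, and n-BuLi then DMF would give ynal F9. Setting out from 15, CrCl2 with catalytic NiCl2 (DMF/THF) would couple the vinyl iodide with F9 to the C3 carbinol F10. Dess–Martin periodinane would give ynone F11, and DDQ would remove the benzyl ether to rejoin the route at 17.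

## Further compounds

F1 | step 13 | C8 bromohydrin of 21 with the C8 oxygen configured as in 30 (C10 epimers) | BrC[C@@H](O)[C@@H](C(=C)CO[Si](CC)(CC)CC)[C@H](O[Si](CC)(CC)CC)/C=C(/CO[Si](C)(C)C(C)(C)C)C1=CC(=O)C(C)O1
F2 | step 13 | C8–C9 terminal epoxide derived from F1 (C10 epimers) | C1O[C@H]1[C@@H](C(=C)CO[Si](CC)(CC)CC)[C@H](O[Si](CC)(CC)CC)/C=C(/CO[Si](C)(C)C(C)(C)C)C2=CC(=O)C(C)O2
F3 | step 12 | 3-(TBSO)-2-methylfuran (silyl dienol ether) form of 18 | CON(C)C(=O)[C@@H](C(=C)CO[Si](CC)(CC)CC)[C@H](O[Si](CC)(CC)CC)/C=C(/CO[Si](C)(C)C(C)(C)C)c1cc(O[Si](C)(C)C(C)(C)C)c(C)o1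
F4 | step 12 | 3-(TBSO)-2-methylfuran form of bromomethyl ketone 21 | BrCC(=O)[C@@H](C(=C)CO[Si](CC)(CC)CC)[C@H](O[Si](CC)(CC)CC)/C=C(/CO[Si](C)(C)C(C)(C)C)c1cc(O[Si](C)(C)C(C)(C)C)c(C)o1
F5 | step 14 | C8 epimer of 24 (8S alcohol) | C=C(CO[Si](CC)(CC)CC)[C@@H]1[C@@H](O)C[C@]2(C)OC(=CC2=O)/C(CO[Si](C)(C)C(C)(C)C)=C\[C@H]1O[Si](CC)(CC)CC
F6 | step 8 | allylic chloride corresponding to 14 (2-(3-chloroprop-1-en-2-yl) amide) | CON(C)C(=O)[C@@H](C(=C)CCl)[C@H](O[Si](CC)(CC)CC)/C=C(\I)CO[Si](C)(C)C(C)(C)C
F7 | step 8 | allylic acetate corresponding to 14 | CON(C)C(=O)[C@@H](C(=C)COC(C)=O)[C@H](O[Si](CC)(CC)CC)/C=C(\I)CO[Si](C)(C)C(C)(C)C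
F8 | step 10 | 1-[(but-3-yn-2-yloxy)methyl]-4-methoxybenzene (racemic) | CC(OCc1ccc(OC)cc1)C#C
F9 | step 10 | 4-(4-methoxybenzyloxy)pent-2-ynal (racemic) | CC(OCc1ccc(OC)cc1)C#CC=O
F10 | step 10 | C3 carbinol from coupling of 15 with F9 (C3 and C10 epimers) | CON(C)C(=O)[C@@H](C(=C)CO[Si](CC)(CC)CC)[C@H](O[Si](CC)(CC)CC)/C=C(/CO[Si](C)(C)C(C)(C)C)C(O)C#CC(C)OCc1ccc(OC)cc1
F11 | step 10 | 4-methoxybenzyl ether of ynone 17 (C10 epimers) | CON(C)C(=O)[C@@H](C(=C)CO[Si](CC)(CC)CC)[C@H](O[Si](CC)(CC)CC)/C=C(/CO[Si](C)(C)C(C)(C)C)C(=O)C#CC(C)OCc1ccc(OC)cc1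
A1 | alternative 1 | 1,10-epoxide of the ten-membered 3-oxo-4Z-germacranolide (trans epoxide, C15 silyl ether, C8 3-methylbutanoate) | C=C1C(=O)O[C@@H]2/C=C(/CO[Si](C)(C)C(C)(C)C)C(=O)C[C@H]3O[C@]3(C)C[C@@H](OC(=O)CC(C)C)[C@@H]12
A2 | alternative 1 | bridged 2,3-dihydrofuran-3-ol (C1 alcohol of the furanone) | C=C1C(=O)O[C@@H]2/C=C(/CO[Si](C)(C)C(C)(C)C)C3=C[C@@H](O)[C@](C)(C[C@@H](OC(=O)CC(C)C)[C@@H]12)O3
A3 | alternative 2 | thirteen-membered allyl propargyl ether (C8 trans to C13 on the C7=C11 alkene) | O1CC#CC2(OCCO2)C[C@H](O[Si](C)(C)C(C)(C)C)[C@@](C)(OCOC)C[C@@H](O[Si](C)(C)C(C)(C)C)/C=C(\COCc2ccc(OC)cc2)C1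
A4 | alternative 2 | ten-membered cycloalkynol with C6 hydroxyl and C7 2-propenyl arm | O[C@@H]1C#CC2(OCCO2)C[C@H](O[Si](C)(C)C(C)(C)C)[C@@](C)(OCOC)C[C@@H](O[Si](C)(C)C(C)(C)C)[C@H]1C(=C)COCc1ccc(OC)cc1
A5 | alternative 3 | carvone-derived bicyclic C1 tertiary alcohol with acrylic acid arm (ring-fusion configuration at C1 and C6 left open, both centres being lost) | C=C(C(=O)O)[C@@H]1[C@H](OC(=O)CC(C)C)C=C(C)C2(O)C[C@@H](O[Si](CC)(CC)CC)C(CO[Si](C)(C)C(C)(C)C)=CC12
A6 | alternative 3 | ten-membered 9-en-1-one with trans-lactone and Z C4=C5 alkene | C=C1C(=O)O[C@@H]2/C=C(/CO[Si](C)(C)C(C)(C)C)[C@H](O[Si](CC)(CC)CC)CC(=O)/C(C)=C\[C@@H](OC(=O)CC(C)C)[C@@H]12
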